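## Retrosynthetic overview

1. Target ⇐ desilylation, Heck coupling with 4-iodophenol and O-acryloylation of the primary alcohol of a bis-silylated diol; the diol ⇐ hydride opening of a cis-fused, all-exo 3,6-diaryl furo[3,4-c]furan-1-one.
2. The lactone ring (third ring made, later opened) ⇐ acid-triggered ring expansion of a donor–acceptor cyclopropane, a 2,6-diaryl-3-oxabicyclo[3.1.0]hexane-1-carboxylate, to the γ-butyrolactone; this fixes C8 and C7'.
3. The cyclopropane (second ring) ⇐ cyclopropanation of methyl (R)-2-aryl-2,5-dihydrofuran-3-carboxylate with an aryldiazomethane, anti to the resident aryl; this fixes C8'.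
4. The C7 stereocentre ⇐ a new enantioselective Heck arylation of methyl 4,5-dihydrofuran-3-carboxylate; the oxolane ring (first ring) is bought as 2,3-dihydrofuran and C-acylated with trichloroacetyl chloride.
5. Both guaiacyl units ⇐ one aryl bromide from catechol (methylation, bromination, silylation); formylation gives the second copy as the aldehyde.

Assumptions and conventions: lignan numbering is used for orientation (C7–C8–C9 = ArCH–CH–CH2O of the unit whose aryl sits on the ring, primed atoms = the ArCH(OH)–CH–CH2O unit); the target is read as 7S,8R,7'S,8'R; Ar = 3-methoxy-4-[(triisopropylsilyl)oxy]phenyl; the sense of induction in step 5 is assigned by analogy and is not established.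

## Route

Step 1
Reactants: 1 catechol (benzene-1,2-diol)
Product: 2 2-methoxyphenol
Conditions: MeI (0.95 equiv), K2CO3 (1.0 equiv), acetone, reflux; distillation
Reagents that add atoms: iodomethane, CI
Why: Williamson mono-O-methylation of the catechol monoanion with slightly substoichiometric MeI gives the mono-ether (statistical selectivity), which is separated from catechol and veratrole by distillation.

Step 2
Reactants: 2 2-methoxyphenol
Product: 4 (4-bromo-2-methoxyphenoxy)triisopropylsilane, via 4-bromo-2-methoxyphenol 3 (not isolated)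
Conditions: NBS (1.0 equiv), DMF, 0 °C; then imidazole (2.5 equiv), i-Pr3SiCl (1.2 equiv), rt
Reagents that add atoms: N-bromosuccinimide, O=C1CCC(=O)N1Br; chlorotri(propan-2-yl)silane, CC(C)[Si](Cl)(C(C)C)C(C)C
Why: electrophilic aromatic bromination goes para to the free hydroxyl (the stronger director), and the phenol is then silylated in the same pot to a fluoride-labile ether that survives organolithium, acid and hydride steps.

Step 3
Reactants: 4 (4-bromo-2-methoxyphenoxy)triisopropylsilane
Product: 6 3-methoxy-4-[(triisopropylsilyl)oxy]benzaldehyde, via aryllithium 5 (not isolated)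
Conditions: n-BuLi (1.05 equiv), THF, −78 °C; DMF (1.5 equiv), −78 → 0 °C; 1 M HCl
Reagents that add atoms: N,N-dimethylformamide, CN(C)C=O
Why: bromine–lithium exchange followed by Bouveault formylation of the aryllithium with DMF gives the aldehyde after hydrolysis of the hemiaminal.

Step 4
Reactants: 7 2,3-dihydrofuran; 8 trichloroacetyl chloride
Product: 10 methyl 4,5-dihydrofuran-3-carboxylate, via trichloromethyl ketone 9 (not isolated)
Conditions: pyridine (1.1 equiv), CH2Cl2, 0 °C → rt; then MeOH, K2CO3 (1.5 equiv), rt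
Reagents that add atoms: methanol, CO
Why: the enol ether is C-acylated at its nucleophilic β-carbon (addition–elimination), and haloform-type methanolysis of the trichloromethyl ketone gives the β-alkoxyacrylate ester.

Step 5
Reactants: 4 (4-bromo-2-methoxyphenoxy)triisopropylsilane; 10 methyl 4,5-dihydrofuran-3-carboxylate (3 equiv)
Product: 11 methyl (2R)-2-Ar-2,5-dihydrofuran-3-carboxylate
Conditions: Pd(OAc)2 (5 mol %), (S)-BINAP (10 mol %), Ag2CO3 (0.6 equiv), toluene–THF, 60 °C
Reagents that add atoms: none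
Why: Proposed new method: an enantioselective intermolecular Mizoroki–Heck arylation of a β-alkoxyacrylate locked in a 4,5-dihydrofuran, in which Ag2CO3 strips bromide so that a cationic (S)-BINAP aryl–palladium species binds one alkene face, the aryl migrates to C2 (α to oxygen and β to the ester, so enol-ether polarisation, acrylate polarisation and sterics agree) and sets C2 as R, and the tertiary C3–palladium enolate can only syn-eliminate a C4–H (the C2–H is anti), releasing the conjugated 2,5-dihydrofuran-3-carboxylate without erasing the new stereocentre; the closest known reaction type is the asymmetric Heck arylation of 2,3-dihydrofuran with BINAP-type ligands.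

Step 6
Reactants: 11 methyl (2R)-2-Ar-2,5-dihydrofuran-3-carboxylate; 6 3-methoxy-4-[(triisopropylsilyl)oxy]benzaldehyde (1.5 equiv)
Product: 15 methyl (1R,2R,5R,6S)-2,6-di-Ar-3-oxabicyclo[3.1.0]hexane-1-carboxylate, via tosylhydrazone 12 (not isolated), via aryldiazomethane 13 (not isolated), via pyrazoline 14 (not isolated)
Conditions: 6, TsNHNH2 (1.5 equiv), 1,4-dioxane, rt; then NaOtBu (1.5 equiv), BnEt3NCl (10 mol %), 11, 45 °C; then 90 °C
Reagents that add atoms: none
Why: Bamford–Stevens generation of the electron-rich aryldiazomethane, 1,3-dipolar cycloaddition to the enoate on the face anti to the C2 aryl (this sets C5, the future C8') and thermal N2 extrusion from the 1-pyrazoline give the cyclopropane, whose C6 configuration (expected exo) does not matter because it is reset in step 7.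

Step 7
Reactants: 15 methyl (1R,2R,5R,6S)-2,6-di-Ar-3-oxabicyclo[3.1.0]hexane-1-carboxylate
Product: 16 (3S,3aR,6S,6aS)-3,6-di-Ar-tetrahydro-1H,3H-furo[3,4-c]furan-1-one
Conditions: TfOH (10 mol %), H2O (2 equiv), (CF3)2CHOH–CH2Cl2 1:4, −20 → 0 °C
Reagents that add atoms: water, O
Why: acid-triggered heterolysis of the push–pull C1–C6 bond (donor p-silyloxyaryl, acceptor ester) gives a benzylic cation that the ester carbonyl oxygen captures, so the cyclopropane expands to a γ-butyrolactone (donor–acceptor cyclopropane to lactone ring expansion, water hydrolysing the methoxy-oxocarbenium); cis-fusion of the two five-membered rings forces protonation of C6a on the convex face (C8), reversible benzylic C–O ionisation places the C3 aryl exo (C7'), and C3a and C6 are untouched.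

Step 8
Reactants: 16 (3S,3aR,6S,6aS)-3,6-di-Ar-tetrahydro-1H,3H-furo[3,4-c]furan-1-one
Product: 17 (S)-Ar[(3R,4R,5S)-5-Ar-4-(hydroxymethyl)oxolan-3-yl]methanol
Conditions: LiAlH4 (1.5 equiv), THF, 0 °C; aq. potassium sodium tartrate
Reagents that add atoms: none
Why: hydride reduction of the lactone opens it to the 1,4-diol (primary C9–OH, benzylic C7'–OH) without exposing any epimerisable centre, so all four stereocentres are retained.

Step 9
Reactants: 17 (S)-Ar[(3R,4R,5S)-5-Ar-4-(hydroxymethyl)oxolan-3-yl]methanol; 18 acryloyl chloride (1.05 equiv)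
Product: 19 {(2S,3R,4R)-2-Ar-4-[(S)-Ar(hydroxy)methyl]oxolan-3-yl}methyl prop-2-enoate
Conditions: 2,4,6-collidine (2 equiv), CH2Cl2, −78 → −40 °C
Reagents that add atoms: none
Why: acyl chloride esterification with a hindered pyridine base at low temperature is chemoselective for the primary alcohol over the hindered secondary benzylic one, and the base prevents acid-induced cyclisation of the 1,4-diol.

Step 10
Reactants: 19 {(2S,3R,4R)-2-Ar-4-[(S)-Ar(hydroxy)methyl]oxolan-3-yl}methyl prop-2-enoate; 20 4-iodophenol (1.2 equiv)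
Product: 21 {(2S,3R,4R)-2-Ar-4-[(S)-Ar(hydroxy)methyl]oxolan-3-yl}methyl (2E)-3-(4-hydroxyphenyl)prop-2-enoate
Conditions: Pd(OAc)2 (5 mol %), P(o-tol)3 (10 mol %), Et3N (2 equiv), MeCN, 70 °C
Reagents that add atoms: none
Why: Mizoroki–Heck coupling of the acrylate with the aryl iodide (syn insertion, syn β-hydride elimination) gives the E-cinnamate directly and tolerates the free phenol and the benzylic alcohol.

Step 11
Reactants: 21 {(2S,3R,4R)-2-Ar-4-[(S)-Ar(hydroxy)methyl]oxolan-3-yl}methyl (2E)-3-(4-hydroxyphenyl)prop-2-enoate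
Product: 22 {(2S,3R,4R)-2-(4-hydroxy-3-methoxyphenyl)-4-[(S)-hydroxy(4-hydroxy-3-methoxyphenyl)methyl]oxolan-3-yl}methyl (2E)-3-(4-hydroxyphenyl)prop-2-enoate (CNP0330050.2)
Conditions: Bu4NF (2.2 equiv), AcOH (2.5 equiv), THF, 0 °C
Reagents that add atoms: none
Why: fluoride cleaves both aryl silyl ethers, and the acetic acid buffer keeps the phenols protonated so that the cinnamate ester and the p-hydroxybenzylic alcohol are left alone.

## Compound list

1 | catechol (benzene-1,2-diol) | Oc1ccccc1O | starting material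
2 | 2-methoxyphenol | COc1ccccc1O | intermediate
3 | 4-bromo-2-methoxyphenol | COc1cc(Br)ccc1O | intermediate
4 | (4-bromo-2-methoxyphenoxy)triisopropylsilane | COc1cc(Br)ccc1O[Si](C(C)C)(C(C)C)C(C)C | intermediate
5 | {3-methoxy-4-[(triisopropylsilyl)oxy]phenyl}lithium | COc1cc([Li])ccc1O[Si](C(C)C)(C(C)C)C(C)C | intermediate
6 | 3-methoxy-4-[(triisopropylsilyl)oxy]benzaldehyde | COc1cc(C=O)ccc1O[Si](C(C)C)(C(C)C)C(C)C | intermediate
7 | 2,3-dihydrofuran | C1CC=CO1 | starting material
8 | trichloroacetyl chloride | ClC(=O)C(Cl)(Cl)Cl | starting material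
9 | 2,2,2-trichloro-1-(4,5-dihydrofuran-3-yl)ethan-1-one | O=C(C1=COCC1)C(Cl)(Cl)Cl | intermediate
10 | methyl 4,5-dihydrofuran-3-carboxylate | COC(=O)C1=COCC1 | intermediate
11 | methyl (2R)-2-Ar-2,5-dihydrofuran-3-carboxylate | C1O[C@H](c2ccc(O[Si](C(C)C)(C(C)C)C(C)C)c(OC)c2)C(C(=O)OC)=C1 | intermediate
12 | N'-[(E)-Ar-methylidene]-4-methylbenzenesulfonohydrazide | COc1cc(/C=N/NS(=O)(=O)c2ccc(C)cc2)ccc1O[Si](C(C)C)(C(C)C)C(C)C | intermediate
13 | Ar-diazomethane | COc1cc(C=[N+]=[N-])ccc1O[Si](C(C)C)(C(C)C)C(C)C | intermediate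
14 | methyl (3S,3aR,6R,6aS)-3,6-di-Ar-3,3a,4,6-tetrahydro-6aH-furo[3,4-c]pyrazole-6a-carboxylate (cis-fused 1-pyrazoline anti to the C6 aryl, C3 aryl exo) | C1O[C@H](c3ccc(O[Si](C(C)C)(C(C)C)C(C)C)c(OC)c3)[C@@]2(C(=O)OC)N=N[C@H](c4ccc(O[Si](C(C)C)(C(C)C)C(C)C)c(OC)c4)[C@@H]12 | intermediate
15 | methyl (1R,2R,5R,6S)-2,6-di-Ar-3-oxabicyclo[3.1.0]hexane-1-carboxylate (cyclopropane anti to the C2 aryl, C6 aryl exo) | C1O[C@H](c3ccc(O[Si](C(C)C)(C(C)C)C(C)C)c(OC)c3)[C@@]2(C(=O)OC)[C@H](c4ccc(O[Si](C(C)C)(C(C)C)C(C)C)c(OC)c4)[C@@H]12 | intermediate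
16 | (3S,3aR,6S,6aS)-3,6-di-Ar-tetrahydro-1H,3H-furo[3,4-c]furan-1-one (cis-fused, both aryls exo) | COc1cc([C@@H](O3)[C@H]2CO[C@H](c4ccc(O[Si](C(C)C)(C(C)C)C(C)C)c(OC)c4)[C@H]2C3=O)ccc1O[Si](C(C)C)(C(C)C)C(C)C | intermediate
17 | (S)-Ar[(3R,4R,5S)-5-Ar-4-(hydroxymethyl)oxolan-3-yl]methanol | COc1cc([C@@H](O)[C@H]2CO[C@H](c3ccc(O[Si](C(C)C)(C(C)C)C(C)C)c(OC)c3)[C@H]2CO)ccc1O[Si](C(C)C)(C(C)C)C(C)C | intermediate
18 | acryloyl chloride (prop-2-enoyl chloride) | C=CC(=O)Cl | starting material
19 | {(2S,3R,4R)-2-Ar-4-[(S)-Ar(hydroxy)methyl]oxolan-3-yl}methyl prop-2-enoate | COc1cc([C@@H](O)[C@H]2CO[C@H](c3ccc(O[Si](C(C)C)(C(C)C)C(C)C)c(OC)c3)[C@H]2COC(=O)C=C)ccc1O[Si](C(C)C)(C(C)C)C(C)C | intermediate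
20 | 4-iodophenol | Oc1ccc(I)cc1 | starting material
21 | {(2S,3R,4R)-2-Ar-4-[(S)-Ar(hydroxy)methyl]oxolan-3-yl}methyl (2E)-3-(4-hydroxyphenyl)prop-2-enoate | COc1cc([C@@H](O)[C@H]2CO[C@H](c3ccc(O[Si](C(C)C)(C(C)C)C(C)C)c(OC)c3)[C@H]2COC(=O)/C=C/c2ccc(O)cc2)ccc1O[Si](C(C)C)(C(C)C)C(C)C | intermediate
22 | {(2S,3R,4R)-2-(4-hydroxy-3-methoxyphenyl)-4-[(S)-hydroxy(4-hydroxy-3-methoxyphenyl)methyl]oxolan-3-yl}methyl (2E)-3-(4-hydroxyphenyl)prop-2-enoate | COc1cc([C@@H](O)[C@H]2CO[C@H](c3ccc(O)c(OC)c3)[C@H]2COC(=O)/C=C/c2ccc(O)cc2)ccc1O | target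

## Step count and risks

Total step count: 11 (steps 2, 4 and 6 are two- or three-stage one-pot operations).

Longest linear sequence: 9 steps (1, 2, 5, 6, 7, 8, 9, 10, 11 from catechol; the branch through step 3 is equally long).

The three steps most likely to fail:

Step 5 (the proposed new Heck arylation). The risks are slow insertion into a trisubstituted push–pull alkene, over-arylation, and an unknown level and sense of induction (the antipodal ligand is used if the sense is reversed). The fallback uses known chemistry, sets out from aldehyde 6 and comes back at 11. A DABCO-mediated Morita–Baylis–Hillman reaction of 6 with methyl acrylate gives racemic methyl 2-[Ar(hydroxy)methyl]prop-2-enoate F1. Lipase-catalysed acylative kinetic resolution (Pseudomonas cepacia lipase, vinyl acetate) leaves the (R)-alcohol F2 and removes the antipode as the (S)-acetate F3; if the enzyme prefers the R alcohol, its acetate is methanolysed to F2 instead. O-Allylation with allyl bromide and Ag2O gives the (R)-allyl ether F4. Ring-closing metathesis with the second-generation Grubbs catalyst (CH2Cl2, 40 °C) closes the 2,5-dihydrofuran and delivers 11.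

Step 6 (cyclopropanation). The risks are a sluggish dipolar cycloaddition to the hindered enoate, azine formation from the electron-rich diazo compound, and tautomerisation of the pyrazoline instead of N2 loss. The fallback sets out from 6 (with 11) and comes back at 15. NaBH4 reduces 6 to Ar-methanol F5. Tetrahydrothiophene and TfOH (CH2Cl2, 0 °C) convert it into S-(Ar-methyl)thiolanium triflate F6. Its ylide (Cs2CO3, MeCN) adds to the β-carbon of 11 anti to the aryl and closes the three-membered ring by 1,3-displacement of the sulfide (Michael-initiated ring closure of a semi-stabilised sulfonium ylide), giving 15.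

Step 7 (ring expansion). The risks are competing ionisation of the benzylic oxolane C–O bond next to the cyclopropane and E1 loss of a proton from the benzylic cation. The fallback sets out from 11 (with 6) and comes back at 16. SmI2-mediated reductive ketyl–olefin coupling of 6 with the enoate 11 (THF, t-BuOH, −78 °C) gives a γ-oxido ester that lactonises on work-up. This gives 16 together with its C3 epimer, the (3R,3aR,6S,6aS)-lactone F7, which catalytic TFA equilibrates to 16 by benzylic C–O ionisation and reclosure. Isomers from attack on the other enoate face are removed by chromatography.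

## Further compounds

F1 | step 5 | methyl 2-[Ar(hydroxy)methyl]prop-2-enoate (racemic) | COC(=O)C(=C)C(O)c1ccc(O[Si](C(C)C)(C(C)C)C(C)C)c(OC)c1
F2 | step 5 | methyl 2-[(R)-Ar(hydroxy)methyl]prop-2-enoate | O[C@H](c1ccc(O[Si](C(C)C)(C(C)C)C(C)C)c(OC)c1)C(=C)C(=O)OC
F3 | step 5 | methyl 2-[(S)-(acetyloxy)(Ar)methyl]prop-2-enoate | CC(=O)O[C@@H](c1ccc(O[Si](C(C)C)(C(C)C)C(C)C)c(OC)c1)C(=C)C(=O)OC
F4 | step 5 | methyl 2-[(R)-Ar(prop-2-en-1-yloxy)methyl]prop-2-enoate | C=CCO[C@H](c1ccc(O[Si](C(C)C)(C(C)C)C(C)C)c(OC)c1)C(=C)C(=O)OC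
F5 | step 6 | {3-methoxy-4-[(triisopropylsilyl)oxy]phenyl}methanol | COc1cc(CO)ccc1O[Si](C(C)C)(C(C)C)C(C)C
F6 | step 6 | 1-{3-methoxy-4-[(triisopropylsilyl)oxy]benzyl}thiolan-1-ium trifluoromethanesulfonate | COc1cc(C[S+]2CCCC2)ccc1O[Si](C(C)C)(C(C)C)C(C)C.[O-]S(=O)(=O)C(F)(F)F
F7 | step 7 | (3R,3aR,6S,6aS)-3,6-di-Ar-tetrahydro-1H,3H-furo[3,4-c]furan-1-one (C3 epimer of 16) | COc1cc([C@H](O3)[C@H]2CO[C@H](c4ccc(O[Si](C(C)C)(C(C)C)C(C)C)c(OC)c4)[C@H]2C3=O)ccc1O[Si](C(C)C)(C(C)C)C(C)C
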